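L was the meeting's item: how much of it this flask holds at 30 h, and how near saturation its dissolved Q then stands, the proposed steps being J dissolving reversibly to Q, Q taking D to L, two Q giving G, and two D giving Z.

| flask | J | D | remark | time |
|---|---|---|---|---|
| north-east | 0.026 M | 4 equiv | run made earlier |  |
| south-west | 0.10 M | 4 equiv | run made earlier |  |
| east | 0.052 M | 6 equiv | run made earlier |  |
| flask | 0.052 M | 4.00 equiv |  | 30 h |

- north-east (time / h: L / %, Q / %): 2.00: 2.9, 26.4; 4.00: 7.0, 40.7; 10.0: 23.2, 37.5; 25.0: 36.0, 9.8
- south-west (time / h: L / %, Q / %): 3.00: 4.0, 7.3; 8.00: 11.0, 12.1; 15.0: 18.6, 12.9; 25.0: 29.1, 13.5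
- east (time / h: L / %, Q / %): 6.00: 12.8, 20.9; 12.0: 27.2, 24.7; 20.0: 40.2, 14.2; 25.0: 44.0, 8.4

(each reading ± 0.5 percentage points)

- a species is counted by the J in it: one G counts as two
- given per volume of solution although it is solid: J
- the numbers in the tables scatter with a standard deviation of 0.5 percentage points
- what may be going on: J <-> Q; Q + D -> L; 2 Q -> G; 2 D -> Z
- at the start none of J is in solution
- Q means what is dissolved; the solid is not counted in it

- amount of L at 30 h, in percent of the J charged
- concentration of Q in solution at 30 h, in percent of saturation

The first speaker proposed to follow the partition ratio ρ (a selectivity factor), the percent of J in L over the percent of J in G, since the proposed steps set the rate of L against that of G as cD against cQ, so that at like cQ ρ should climb with cD. Counting no J as solid in the last readings, where cQ was falling, and taking G as the remainder, she read ρ as 0.664 in the north-east run and 0.924 in the east run, at 25.0 h, with charged cD of 0.104 M and 0.312 M. In decimal logarithms, she said, the logarithm of ρ across these two readings, which carry their scatter and come from runs that differ in the J charged as well, climbs 0.301 per power of ten of charged cD, the partition slope. On that slope she put ρ for this flask at 0.818, carrying a ratio read at 25.0 h over to 30 h as her own estimate, and, setting aside as a stand-in the 8.4% of Q held by the east run at its last reading, L at 41.2%.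

The forecast, stepped by hand, gave L 40% (36% to 44%) and Q 19% of saturation (13% to 27%), holding that “Q sits near 0.0125 M until the solid runs out at about 17 h”.

The flask gave L 39.1% and Q 8.60% of saturation.

    J ⇌ Q, rate k1*(cs1 - [Q]) while solid is left; crystals form when [Q] > cs1 (solubility = 39.0 mM, k = 0.00180 min⁻¹)
    Q + D → L (k = 0.0130 M⁻¹ min⁻¹)
    2 Q → G (k = 0.0810 M⁻¹ min⁻¹)
    2 D → Z (k = 0.00360 M⁻¹ min⁻¹)

At 30.0 h this flask held G 54.4% beside its L, a ρ of 0.719, lower than the 0.818 reckoned. The same slope on the neighbour charged with 10.0 equiv of D gives ρ 1.08 and L 47.6%, whereas that neighbour held L 52.6% and G 42.2%, a ρ of 1.25, higher than reckoned. At 30.0 h that neighbour had 12% of its charged D left.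

Readings and results were generated by integration with made-up constants.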